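## Retrosynthetic overview

- The side-chain bond C4'–C5' joins the two fragments. The 4'-CH(CH3) unit is read as a monosubstituted alkene C4'=CH2. Zr-catalysed asymmetric carboalumination with a side-chain trialkylalane puts C5' on C4', sets 4'R, and leaves Al on the carbon that protonolysis turns into the 4'-methyl.
- Enabling feature: the methyl-bearing tertiary CH at C4' (C4' plus its own CH3 are the two alkene carbons). It sits three CH2 groups (C1'–C3') away from the quaternary C2 of the dihydropyran ring of the chroman, so the alkene is unhindered and no activating group has to be removed afterwards.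
- Fragment 1 (alkene 13): C2 comes from (S)-2-methylglycidol, opened twice at CH2 (butenyl Grignard, then the aryl-CH2 Grignard). The benzene ring is bought. The dihydropyran ring is the only ring made, closed before the key step by reductive cyclisation of a hydroxyalkyl-quinone with the C2–O bond intact.
- Fragment 2 (alane 16): C8' comes from (R)-citronellal by methylenation and hydroalumination. After the key step, one hydrogenation removes the benzyl group and the C11'=C12' double bond.

Key step: step 10

Assumption: (−)-(NMI)2ZrCl2 is taken to deliver a higher alkyl group to the same alkene face as a methyl group (the face that gives (R)-2-methylalkylalanes from 1-alkenes); should a model run show the other sense, the (+)-catalyst is used.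

## Route

Step 1
Reactants: 1 (S)-2-methylglycidol; 2 but-3-en-1-ylmagnesium bromide (2.5 equiv)
Product: 3 (R)-2-methylhept-6-ene-1,2-diol
Conditions: CuI (10 mol%), THF, −30 → 0 °C; then aq NH4Cl
Reagents that add atoms: none
Why: Copper-catalysed Grignard opening of the 2,2-disubstituted epoxide at its CH2 terminus (SN2, after the first equivalent of 2 has made the alkoxide) leaves the quaternary carbinol carbon untouched, so the purchased stereocentre is carried into 3 unchanged (the Payne rearrangement of 2-methylglycidol is degenerate and cannot scramble it).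

Step 2
Reactants: 3 (R)-2-methylhept-6-ene-1,2-diol
Product: 5 (R)-2-methyl-2-(pent-4-en-1-yl)oxirane, via primary monotosylate 4 (not isolated)
Conditions: TsCl (1.05 equiv), Et3N, DMAP (cat.), CH2Cl2, 0 °C; then K2CO3, MeOH, 23 °C
Reagents that add atoms: none
Why: Selective sulfonylation of the primary hydroxyl followed by base-induced 3-exo-tet closure by the tertiary alkoxide (Williamson-type epoxide formation) breaks no bond to the stereocentre.

Step 3
Reactants: 6 1,4-dimethoxy-2,5-dimethylbenzene
Product: 7 2-(chloromethyl)-1,4-dimethoxy-3,6-dimethylbenzene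
Conditions: (CH2O)n, HCl (conc. aq + gas), AcOH, 60 °C
Reagents that add atoms: formaldehyde (as paraformaldehyde), C=O; hydrogen chloride, Cl
Why: Blanc chloromethylation of the electron-rich arene, whose two free ring positions are equivalent so that only one mono-chloromethyl product can form, with over-reaction limited by keeping 6 in excess.

Step 4
Reactants: 7 2-(chloromethyl)-1,4-dimethoxy-3,6-dimethylbenzene; 5 (R)-2-methyl-2-(pent-4-en-1-yl)oxirane
Product: 9 (R)-1-(2,5-dimethoxy-3,6-dimethylphenyl)-3-methyloct-7-en-3-ol, via benzylic Grignard reagent 8 (not isolated)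
Conditions: Mg, THF, 0 °C (slow addition of 7); then 5, CuI (10 mol%), −20 → 23 °C; aq NH4Cl
Reagents that add atoms: none
Why: Benzylic Grignard formation and copper-catalysed SN2 opening of the epoxide at its unsubstituted carbon build the two-carbon link (future C3–C4 of the chroman) while the tertiary C–O bond (future O1–C2) stays intact, so 9 keeps the (R) centre.

Step 5
Reactants: 9 (R)-1-(2,5-dimethoxy-3,6-dimethylphenyl)-3-methyloct-7-en-3-ol
Product: 10 (R)-2-(3-hydroxy-3-methyloct-7-en-1-yl)-3,6-dimethylcyclohexa-2,5-diene-1,4-dione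
Conditions: (NH4)2Ce(NO3)6 (2.5 equiv), MeCN/H2O, 0 °C
Reagents that add atoms: water, O
Why: Oxidative demethylation of a para-dimethoxyarene to the para-quinone by the one-electron oxidant (NH4)2Ce(NO3)6 (tetravalent cerium; water adds at the two ipso carbons and methanol leaves) is standard and leaves the tertiary alcohol and the terminal alkene alone.

Step 6
Reactants: 10 (R)-2-(3-hydroxy-3-methyloct-7-en-1-yl)-3,6-dimethylcyclohexa-2,5-diene-1,4-dione
Product: 12 (R)-2,5,8-trimethyl-2-(pent-4-en-1-yl)chroman-6-ol, via cyclic hemiketal 11 (not isolated)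
Conditions: L-ascorbic acid (5 equiv), HCl (0.1 M), MeOH/THF, degassed, 40 °C
Reagents that add atoms: none
Why: Reductive cyclisation of a tocopherolquinone-type 2-(3-hydroxyalkyl)benzoquinone, the reverse of the known two-electron oxidation of a 6-chromanol to its para-quinone: acid closes the tertiary hydroxyl on the C8a carbonyl (six-membered hemiketal 11), loss of water gives the chromanoxylium cation and ascorbic acid reduces it to the phenol, so the dihydropyran ring forms without the C2–O bond ever being broken and C2 stays (R).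

Step 7
Reactants: 12 (R)-2,5,8-trimethyl-2-(pent-4-en-1-yl)chroman-6-ol
Product: 13 (R)-6-(benzyloxy)-2,5,8-trimethyl-2-(pent-4-en-1-yl)chromane
Conditions: BnBr, K2CO3, DMF, 23 °C
Reagents that add atoms: benzyl bromide, BrCc1ccccc1
Why: Williamson etherification of the phenol (the only acidic group) masks it against the alane of the key step, and the benzyl group falls off in the final hydrogenation.

Step 8
Reactants: 14 (R)-citronellal
Product: 15 (R)-4,8-dimethylnona-1,7-diene
Conditions: Ph3PCH3Br, KOt-Bu, THF, 0 → 23 °C
Reagents that add atoms: methyltriphenylphosphonium bromide, C[P+](c1ccccc1)(c1ccccc1)c1ccccc1.[Br-]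
Why: Wittig methylenation of the aldehyde adds the carbon that becomes C5', and the stereocentre, being beta to the carbonyl, cannot epimerise under the basic conditions.

Step 9
Reactants: 15 (R)-4,8-dimethylnona-1,7-diene (3.3 equiv per Al)
Product: 16 tris[(4R)-4,8-dimethylnon-7-en-1-yl]alumane (used as obtained)
Conditions: i-Bu3Al, neat, 110 °C, argon sweep; excess 15 removed in vacuo
Reagents that add atoms: triisobutylaluminium, CC(C)C[Al](CC(C)C)CC(C)C
Why: Hydroalumination by alkene displacement (Ziegler-type): i-Bu3Al loses isobutene on heating and each Al–H adds anti-Markovnikov to the monosubstituted double bond only, leaving the trisubstituted alkene and the C4 stereocentre untouched and giving a donor-free trialkylalane.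

Step 10
Reactants: 13 (R)-6-(benzyloxy)-2,5,8-trimethyl-2-(pent-4-en-1-yl)chromane; 16 tris[(4R)-4,8-dimethylnon-7-en-1-yl]alumane (1.5 equiv)
Product: 18 (2R)-6-(benzyloxy)-2,5,8-trimethyl-2-[(4R,8S)-4,8,12-trimethyltridec-11-en-1-yl]chromane, via branched alkylalane 17 (not isolated)
Conditions: (−)-(NMI)2ZrCl2 [(−)-bis(1-neomenthylindenyl)zirconium dichloride] (8 mol%), CH2Cl2, 0 → 23 °C; then 2 M HCl, 0 °C
Reagents that add atoms: none
Why: Zirconium-catalysed asymmetric carboalumination (ZACA reaction) of a 1-alkene with a higher trialkylalane is the closest known reaction type and is used as such: the chiral cationic zirconocene alkyl formed from the catalyst and 16 inserts the monosubstituted alkene of 13 (Zr to the terminal carbon, the side-chain CH2 that is C5' to C4'), and Zr-to-Al exchange releases the 2-branched alkylalane 17 and regenerates the zirconium alkyl. Protonolysis of the C–Al bond on work-up turns the former terminal alkene carbon into the 4'-methyl group, so the C4'–C5' bond, the methyl branch and the C4' configuration all come from this one operation. No ring is closed in this step. C4' is set under reagent control by the catalyst (C2 and C8' are too remote to matter), and the (−)-catalyst should place the alkyl group on the face that corresponds to (R)-2-methylalkylalanes in methylalumination, which is 4'R here. The step needs regioselectivity (Al at the terminal carbon), secured by the monosubstituted alkene; chemoselectivity, secured because the trisubstituted alkenes of 16 and the benzyl-protected arene do not insert; and suppression of beta-hydride transfer (hydrometalation or the cyclic zirconacycle path), for which CH2Cl2 and a donor-free alane are chosen.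

Step 11
Reactants: 18 (2R)-6-(benzyloxy)-2,5,8-trimethyl-2-[(4R,8S)-4,8,12-trimethyltridec-11-en-1-yl]chromane
Product: 19 beta-tocopherol
Conditions: H2 (3 bar), Pd/C, EtOAc, 23 °C
Reagents that add atoms: none
Why: Heterogeneous hydrogenation saturates the trisubstituted C11'=C12' double bond (C12' is not a stereocentre) and hydrogenolyses the benzyl ether in the same operation, leaving the three stereocentres untouched.

## Compound list

1 | (S)-2-methylglycidol [(2S)-(2-methyloxiran-2-yl)methanol] | C[C@]1(CO)CO1 | starting material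
2 | but-3-en-1-ylmagnesium bromide | C=CCC[Mg]Br | starting material
3 | (R)-2-methylhept-6-ene-1,2-diol | C[C@](O)(CO)CCCC=C | intermediate
4 | (R)-2-hydroxy-2-methylhept-6-en-1-yl 4-methylbenzenesulfonate | C[C@](O)(COS(=O)(=O)c1ccc(C)cc1)CCCC=C | intermediate
5 | (R)-2-methyl-2-(pent-4-en-1-yl)oxirane | C[C@]1(CO1)CCCC=C | intermediate
6 | 1,4-dimethoxy-2,5-dimethylbenzene | COc1cc(C)c(OC)cc1C | starting material
7 | 2-(chloromethyl)-1,4-dimethoxy-3,6-dimethylbenzene | ClCc1c(C)c(OC)cc(C)c1OC | intermediate
8 | (2,5-dimethoxy-3,6-dimethylbenzyl)magnesium chloride | Cl[Mg]Cc1c(C)c(OC)cc(C)c1OC | intermediate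
9 | (R)-1-(2,5-dimethoxy-3,6-dimethylphenyl)-3-methyloct-7-en-3-ol | C[C@](O)(CCc1c(C)c(OC)cc(C)c1OC)CCCC=C | intermediate
10 | (R)-2-(3-hydroxy-3-methyloct-7-en-1-yl)-3,6-dimethylcyclohexa-2,5-diene-1,4-dione | C[C@](O)(CCC1=C(C)C(=O)C=C(C)C1=O)CCCC=C | intermediate
11 | (2R)-8a-hydroxy-2,5,8-trimethyl-2-(pent-4-en-1-yl)-2,3,4,8a-tetrahydro-6H-chromen-6-one (cyclic hemiketal, both C8a epimers) | C[C@@]1(CCCC=C)CCC2=C(C)C(=O)C=C(C)C2(O)O1 | intermediate
12 | (R)-2,5,8-trimethyl-2-(pent-4-en-1-yl)chroman-6-ol | Cc1cc(O)c(C)c2c1O[C@](C)(CCCC=C)CC2 | intermediate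
13 | (R)-6-(benzyloxy)-2,5,8-trimethyl-2-(pent-4-en-1-yl)chromane | Cc1cc(OCc3ccccc3)c(C)c2c1O[C@](C)(CCCC=C)CC2 | intermediate
14 | (R)-citronellal | C[C@H](CCC=C(C)C)CC=O | starting material
15 | (R)-4,8-dimethylnona-1,7-diene | C=CC[C@H](C)CCC=C(C)C | intermediate
16 | tris[(4R)-4,8-dimethylnon-7-en-1-yl]alumane | CC(C)=CCC[C@@H](C)CCC[Al](CCC[C@H](C)CCC=C(C)C)CCC[C@H](C)CCC=C(C)C | intermediate
17 | {(2R,6S)-2-[3-((2R)-6-(benzyloxy)-2,5,8-trimethylchroman-2-yl)propyl]-6,10-dimethylundec-9-en-1-yl}bis[(4R)-4,8-dimethylnon-7-en-1-yl]alumane | Cc1cc(OCc3ccccc3)c(C)c2c1O[C@](C)(CCC[C@H](C[Al](CCC[C@H](C)CCC=C(C)C)CCC[C@H](C)CCC=C(C)C)CCC[C@H](C)CCC=C(C)C)CC2 | intermediate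
18 | (2R)-6-(benzyloxy)-2,5,8-trimethyl-2-[(4R,8S)-4,8,12-trimethyltridec-11-en-1-yl]chromane (8'S only because the double bond changes the CIP priorities; same spatial arrangement as 8'R in the target) | Cc1cc(OCc3ccccc3)c(C)c2c1O[C@](C)(CCC[C@H](C)CCC[C@H](C)CCC=C(C)C)CC2 | intermediate
19 | beta-tocopherol, (2R)-2,5,8-trimethyl-2-[(4R,8R)-4,8,12-trimethyltridecyl]chroman-6-ol | Cc1cc(O)c(C)c2c1O[C@](C)(CCC[C@H](C)CCC[C@H](C)CCCC(C)C)CC2 | target

## Step count and risks

Total step count: 11. Longest linear sequence: 8 steps (steps 1, 2, 4, 5, 6, 7, 10, 11).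

**Risk 1, step 10 (key step).** Beta-hydride transfer from the long-chain alane may reduce the alkene of 13 instead of alkylating it, alkyl transfer may be slow, and facial control at C4' may be incomplete, which would leave a 4'-epimer that cannot be separated.

The fallback sets out from 13 and 15 and comes back at 18. It forms the same C4'–C5' bond by a copper-catalysed asymmetric conjugate addition.
- Oxidative cleavage of the terminal alkene of 13 (OsO4 cat., NaIO4, 2,6-lutidine, dioxane/H2O) gives 4-[(2R)-6-(benzyloxy)-2,5,8-trimethylchroman-2-yl]butanal F1.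
- Horner–Wadsworth–Emmons reaction with diethyl [(pyridin-2-ylsulfonyl)methyl]phosphonate (NaH, THF) gives 2-{[(1E)-5-((2R)-6-(benzyloxy)-2,5,8-trimethylchroman-2-yl)pent-1-en-1-yl]sulfonyl}pyridine F2, in which C4' is the beta-carbon and the future methyl carbon carries the sulfonyl group.
- From 15, hydroboration of the terminal alkene (9-BBN, then NaOH/H2O2) gives (R)-4,8-dimethylnon-7-en-1-ol F3.
- Appel bromination (CBr4, PPh3) gives (R)-9-bromo-2,6-dimethylnon-2-ene F4, and Mg in Et2O gives [(4R)-4,8-dimethylnon-7-en-1-yl]magnesium bromide F5.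
- Addition of F5 to F2 (CuCl, Tol-BINAP, t-BuOMe, −40 °C; the ligand antipode is chosen in a model addition so that the alkyl group enters the face giving the (R)-sulfone) gives 2-({(2R,6S)-2-[3-((2R)-6-(benzyloxy)-2,5,8-trimethylchroman-2-yl)propyl]-6,10-dimethylundec-9-en-1-yl}sulfonyl)pyridine F6.
- Reductive desulfonylation (Na(Hg), Na2HPO4, MeOH/THF) turns the CH2SO2 group into the 4'-methyl and gives 18.

**Risk 2, step 6.** The quinone may be reduced to its hydroquinone faster than the tertiary hydroxyl closes onto the C8a carbonyl, so that ring closure stalls. Acid strong enough to force it may ionise the tertiary carbinol and erode the C2 configuration.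

The fallback sets out from 10 and comes back at 12. It separates reduction and ring closure.
- Aqueous Na2S2O4 (EtOAc/H2O) reduces 10 to (R)-2-(3-hydroxy-3-methyloct-7-en-1-yl)-3,6-dimethylbenzene-1,4-diol F7.
- F7 is cyclodehydrated under argon with catalytic p-TsOH in toluene at 40 °C, with a few mol% of quinone 10 added as redox mediator. Closure again runs through the quinone hemiketal with F7 as the terminal reductant (the classical two-stage quinone, hydroquinone, chromanol sequence) and gives 12.

**Risk 3, step 4.** Wurtz-type homocoupling may compete while the electron-rich benzylic chloride is converted into its Grignard reagent, and opening of the 2,2-disubstituted epoxide may be slow.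

The fallback sets out from 7 and comes back at 9. It makes the same C–C bond with a sulfone-stabilised carbanion.
- Displacement of chloride from 7 with PhSO2Na (DMF, 60 °C) gives 1,4-dimethoxy-2,5-dimethyl-3-[(phenylsulfonyl)methyl]benzene F8.
- Deprotonation (n-BuLi, THF, −78 °C) and opening of epoxide 5 at its CH2 carbon in the presence of BF3·OEt2 gives (3R)-1-(2,5-dimethoxy-3,6-dimethylphenyl)-3-methyl-1-(phenylsulfonyl)oct-7-en-3-ol F9 (both C1 epimers).
- Reductive cleavage of the benzylic C–S bond (Na(Hg), Na2HPO4, MeOH) gives 9.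

## Further compounds

F1 | step 10 | 4-[(2R)-6-(benzyloxy)-2,5,8-trimethylchroman-2-yl]butanal | Cc1cc(OCc3ccccc3)c(C)c2c1O[C@](C)(CCCC=O)CC2
F2 | step 10 | 2-{[(1E)-5-((2R)-6-(benzyloxy)-2,5,8-trimethylchroman-2-yl)pent-1-en-1-yl]sulfonyl}pyridine | Cc1cc(OCc3ccccc3)c(C)c2c1O[C@](C)(CCC/C=C/S(=O)(=O)c3ccccn3)CC2
F3 | step 10 | (R)-4,8-dimethylnon-7-en-1-ol | OCCC[C@H](C)CCC=C(C)C
F4 | step 10 | (R)-9-bromo-2,6-dimethylnon-2-ene | BrCCC[C@H](C)CCC=C(C)C
F5 | step 10 | [(4R)-4,8-dimethylnon-7-en-1-yl]magnesium bromide | Br[Mg]CCC[C@H](C)CCC=C(C)C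
F6 | step 10 | 2-({(2R,6S)-2-[3-((2R)-6-(benzyloxy)-2,5,8-trimethylchroman-2-yl)propyl]-6,10-dimethylundec-9-en-1-yl}sulfonyl)pyridine | Cc1cc(OCc3ccccc3)c(C)c2c1O[C@](C)(CCC[C@H](CS(=O)(=O)c3ccccn3)CCC[C@H](C)CCC=C(C)C)CC2
F7 | step 6 | (R)-2-(3-hydroxy-3-methyloct-7-en-1-yl)-3,6-dimethylbenzene-1,4-diol | C[C@](O)(CCc1c(C)c(O)cc(C)c1O)CCCC=C
F8 | step 4 | 1,4-dimethoxy-2,5-dimethyl-3-[(phenylsulfonyl)methyl]benzene | O=S(=O)(Cc1c(C)c(OC)cc(C)c1OC)c1ccccc1
F9 | step 4 | (3R)-1-(2,5-dimethoxy-3,6-dimethylphenyl)-3-methyl-1-(phenylsulfonyl)oct-7-en-3-ol | C[C@](O)(CC(c1c(C)c(OC)cc(C)c1OC)S(=O)(=O)c1ccccc1)CCCC=C
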